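**Plan**

- Feature: ring A is a hexasubstituted benzene in which oxygen (C2, C4, C6) and carbon substituents (butyryl C1, prenyl C3, ring B benzyl C5) alternate. The three oxygens can come from a ketene carbonyl, a 3-alkoxycyclobutenone and an ynol ether.
- Retrosynthesis: the prenyl terminus is cut back to allyl (cross-metathesis), the ethers are stripped and the butyryl–C1 bond is cut (Friedel–Crafts). Ring A is then cut at C3–C4 and C1–C2 into a siloxyalkyne and a 3-ethoxy-4-benzylcyclobutenone.
- The cyclobutenone is cut into ethoxyacetylene and the ketene of a ring B arylpropanoyl chloride; ring B is bought as 2,4,6-trihydroxytoluene.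
- Forward: ring B is acetylated, methylated para to acetyl, formylated, benzylated and homologated. A ketene/alkyne [2+2] gives the cyclobutenone, the benzannulation builds ring A on the benzylic carbon, and acylation, ether cleavage, metathesis and desilylation finish.
- Design: the prenyl group travels as allyl through the two Lewis acid steps. The ring B hydroxyls ortho to acetyl are benzyl ethers, so the methoxy group para to acetyl is the only methyl ether present.
- Stereochemistry: the target has no stereocentre and no E/Z alkene; the racemic centre of the cyclobutenone disappears on ring opening.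

Key step: step 8

Step 1
Reactants: 1 2,4,6-trihydroxytoluene
Product: 2 1-(2,4,6-trihydroxy-3-methylphenyl)ethanone
Conditions: AcCl, AlCl3, PhNO2, 0 → 60 °C; then ice/HCl
Reagents that add atoms: acetyl chloride, CC(=O)Cl
Why: Friedel–Crafts C-acylation of a phloroglucinol; the two free ring carbons are equivalent and the first acyl group deactivates the ring towards a second.

Step 2
Reactants: 2 1-(2,4,6-trihydroxy-3-methylphenyl)ethanone
Product: 3 1-(2,6-dihydroxy-4-methoxy-3-methylphenyl)ethanone
Conditions: Me2SO4 (1 equiv), K2CO3, acetone, reflux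
Reagents that add atoms: dimethyl sulfate, COS(=O)(=O)OC
Why: Williamson O-methylation with limiting reagent should select the hydroxyl para to acetyl, the most acidic one and the only one not hydrogen-bonded to the carbonyl, as is usual for phloracetophenones.

Step 3
Reactants: 3 1-(2,6-dihydroxy-4-methoxy-3-methylphenyl)ethanone
Product: 4 3-acetyl-2,4-dihydroxy-6-methoxy-5-methylbenzaldehyde
Conditions: Cl2CHOMe, TiCl4, CH2Cl2, −10 °C → rt; then aq. HCl
Reagents that add atoms: dichloromethyl methyl ether, COC(Cl)Cl; water, O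
Why: Rieche formylation, in which the titanium phenoxide directs the electrophile to the only free ring carbon (ortho to OH); it avoids the chromone formation that a Vilsmeier reagent causes with ortho-hydroxyacetophenones.

Step 4
Reactants: 4 3-acetyl-2,4-dihydroxy-6-methoxy-5-methylbenzaldehyde
Product: 5 3-acetyl-2,4-bis(benzyloxy)-6-methoxy-5-methylbenzaldehyde
Conditions: BnBr (excess), K2CO3, cat. Bu4NI, DMF, 60 °C
Reagents that add atoms: benzyl bromide, BrCc1ccccc1
Why: Williamson etherification of both chelated phenols; carbonate in a dipolar aprotic solvent favours O- over C-alkylation of the fully substituted ring.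

Step 5
Reactants: 5 3-acetyl-2,4-bis(benzyloxy)-6-methoxy-5-methylbenzaldehyde
Product: 9 3-[3-acetyl-2,4-bis(benzyloxy)-6-methoxy-5-methylphenyl]propanoic acid, via arylidene Meldrum's acid 6 (not isolated), via benzyl Meldrum's acid 7 (not isolated), via malonic acid 8 (not isolated)
Conditions: Meldrum's acid, HCO2H/Et3N (5:2), 100 °C
Reagents that add atoms: Meldrum's acid (2,2-dimethyl-1,3-dioxane-4,6-dione), CC1(C)OC(=O)CC(=O)O1
Why: Knoevenagel condensation, hydride transfer from formate to the alkylidene, then hydrolysis and decarboxylation in one pot give the 3-arylpropanoic acid; no metal or hydrogen is used, so benzyl ethers and the hindered ketone are left alone.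

Step 6
Reactants: 9 3-[3-acetyl-2,4-bis(benzyloxy)-6-methoxy-5-methylphenyl]propanoic acid; 10 ethoxyacetylene
Product: 13 4-[[3-acetyl-2,4-bis(benzyloxy)-6-methoxy-5-methylphenyl]methyl]-3-ethoxycyclobut-2-en-1-one (racemic), via acid chloride 11 (not isolated), via ketene 12 (not isolated)
Conditions: (COCl)2, cat. DMF, CH2Cl2, 0 °C → rt, evaporate; then 10 (excess), Et3N, CH2Cl2, 0 °C → rt, slow addition of 11
Reagents that add atoms: none
Why: Dehydrochlorination gives the monoalkylketene, and its [2+2] cycloaddition with ethoxyacetylene (ketene carbonyl carbon to the unsubstituted alkyne carbon) is the standard entry to 4-alkyl-3-ethoxycyclobutenones; slow addition into excess alkyne holds back ketene dimerisation, and the new stereocentre is racemic and later lost.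

Step 7
Reactants: 14 ethyl but-3-enoate
Product: 17 triisopropyl(pent-4-en-1-yn-1-yloxy)silane, via dibromo enolate 15 (not isolated), via lithium ynolate 16 (not isolated)
Conditions: CH2Br2, lithium 2,2,6,6-tetramethylpiperidide (LiTMP), THF, −78 °C; n-BuLi, −78 → 0 °C; i-Pr3SiCl, −78 °C → rt
Reagents that add atoms: dibromomethane, BrCBr; chlorotriisopropylsilane, CC(C)[Si](Cl)(C(C)C)C(C)C
Why: Kowalski ester homologation: addition of LiCHBr2, enolisation, bromine–lithium exchange and 1,2-shift give the ynolate, which the bulky chlorosilane traps on oxygen; the cold addition step limits deprotonation of the β,γ-unsaturated ester.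

Step 8
Reactants: 13 4-[[3-acetyl-2,4-bis(benzyloxy)-6-methoxy-5-methylphenyl]methyl]-3-ethoxycyclobut-2-en-1-one (racemic); 17 triisopropyl(pent-4-en-1-yn-1-yloxy)silane
Product: 22 1-[2,6-bis(benzyloxy)-3-[[2-ethoxy-6-hydroxy-5-(prop-2-enyl)-4-(triisopropylsilyloxy)phenyl]methyl]-4-methoxy-5-methylphenyl]ethanone, via vinylketene 18 (not isolated), via vinylcyclobutenone 19 (not isolated), via dienylketene 20 (not isolated), via cyclohexadienone 21 (not isolated)
Conditions: 17 (2 equiv), PhMe (0.1 M), sealed tube, 110 °C then 140 °C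
Reagents that add atoms: none
Why: Danheiser benzannulation: heat opens 13 by a 4π electrocyclic reaction to ethoxyvinylketene 18, whose ketene C=C adds the siloxyalkyne in a [2+2] cycloaddition to 19; 19 opens to dienylketene 20, which closes ring A by a thermal 6π electrocyclisation between the ketene carbon and the benzyl-bearing diene terminus, and dienone 21 tautomerises to the phenol. The closest known reactions are the benzannulations of alkyl-substituted cyclobutenones with trialkylsiloxyalkynes to resorcinol monosilyl ethers and the thermal opening of 4-substituted 3-alkoxycyclobutenones to alkoxyvinylketenes. No stereocentre is formed, and the racemic centre of 13 is destroyed in the first ring opening. The step needs regioselectivity in the [2+2] addition, and the polarisation of the ynol ether secures it: its nucleophilic allyl-bearing carbon attacks the ketene carbonyl carbon and its oxygen-bearing carbon bonds to the ketene α-carbon, so allyl ends ortho to the new hydroxyl and the one unsubstituted CH lies between the two ether oxygens. It also needs the benzylic substituent to rotate outward on ring opening, as expected on steric grounds, which leaves hydrogen inside the diene terminus and allows the 6π closure. Because the vinylogous ester opens less readily than an alkylcyclobutenone, the alkyne is used in excess, the solution is dilute and the temperature is raised only as far as needed.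

Step 9
Reactants: 22 1-[2,6-bis(benzyloxy)-3-[[2-ethoxy-6-hydroxy-5-(prop-2-enyl)-4-(triisopropylsilyloxy)phenyl]methyl]-4-methoxy-5-methylphenyl]ethanone; 23 butanoyl chloride
Product: 24 1-[3-[[3-acetyl-2,4-bis(benzyloxy)-6-methoxy-5-methylphenyl]methyl]-2-ethoxy-4-hydroxy-5-(prop-2-enyl)-6-(triisopropylsilyloxy)phenyl]butan-1-one
Conditions: TiCl4, CH2Cl2, −78 → −20 °C
Reagents that add atoms: none
Why: Friedel–Crafts acylation at the single unsubstituted carbon of ring A, para to the titanium phenoxide and ortho to two ether oxygens; ring B is fully substituted, the monosubstituted alkene is far less nucleophilic than the arene, and the low temperature spares the ethers.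

Step 10
Reactants: 24 1-[3-[[3-acetyl-2,4-bis(benzyloxy)-6-methoxy-5-methylphenyl]methyl]-2-ethoxy-4-hydroxy-5-(prop-2-enyl)-6-(triisopropylsilyloxy)phenyl]butan-1-one
Product: 25 1-[3-[(3-acetyl-2,4-dihydroxy-6-methoxy-5-methylphenyl)methyl]-2,4-dihydroxy-5-(prop-2-enyl)-6-(triisopropylsilyloxy)phenyl]butan-1-one
Conditions: BCl3, C6HMe5, CH2Cl2, −78 → 0 °C; then H2O
Reagents that add atoms: none
Why: Lewis acid ether cleavage: BCl3 with pentamethylbenzene as benzyl cation scavenger removes aryl benzyl ethers at −78 °C, and on warming the ethyl ether is cleaved through a boron chelate between the butyryl carbonyl and the ethoxy oxygen (the bulky silyl ether on the other side does not chelate); the non-chelated methoxy group and the allyl group should persist at or below 0 °C.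

Step 11
Reactants: 25 1-[3-[(3-acetyl-2,4-dihydroxy-6-methoxy-5-methylphenyl)methyl]-2,4-dihydroxy-5-(prop-2-enyl)-6-(triisopropylsilyloxy)phenyl]butan-1-one
Product: 26 1-[3-[(3-acetyl-2,4-dihydroxy-6-methoxy-5-methylphenyl)methyl]-2,4-dihydroxy-5-(3-methylbut-2-enyl)-6-(triisopropylsilyloxy)phenyl]butan-1-one
Conditions: 2-methylbut-2-ene (excess), second-generation Grubbs catalyst (H2IMes)(PCy3)Cl2Ru=CHPh (5 mol %), CH2Cl2, 40 °C
Reagents that add atoms: 2-methylbut-2-ene, CC=C(C)C
Why: Olefin cross-metathesis of an allylarene with excess 2-methylbut-2-ene is the established way to turn allyl into prenyl, and it tolerates free phenols and aryl ketones.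

Step 12
Reactants: 26 1-[3-[(3-acetyl-2,4-dihydroxy-6-methoxy-5-methylphenyl)methyl]-2,4-dihydroxy-5-(3-methylbut-2-enyl)-6-(triisopropylsilyloxy)phenyl]butan-1-one
Product: 27 1-[3-[(3-acetyl-2,4-dihydroxy-6-methoxy-5-methylphenyl)methyl]-2,4,6-trihydroxy-5-(3-methylbut-2-enyl)phenyl]butan-1-one
Conditions: Bu4NF, AcOH, THF, 0 °C
Reagents that add atoms: none
Why: Fluoride cleavage of the aryl silyl ether under buffered, non-acidic conditions that should leave the prenyl alkene and the methylene bridge untouched.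

**Compound list**

1 | 2,4,6-trihydroxytoluene (2-methylbenzene-1,3,5-triol) | Cc1c(O)cc(O)cc1O | starting material
2 | 1-(2,4,6-trihydroxy-3-methylphenyl)ethanone | CC(=O)c1c(O)c(C)c(O)cc1O | intermediate
3 | 1-(2,6-dihydroxy-4-methoxy-3-methylphenyl)ethanone | CC(=O)c1c(O)c(C)c(OC)cc1O | intermediate
4 | 3-acetyl-2,4-dihydroxy-6-methoxy-5-methylbenzaldehyde | O=Cc1c(O)c(C(C)=O)c(O)c(C)c1OC | intermediate
5 | 3-acetyl-2,4-bis(benzyloxy)-6-methoxy-5-methylbenzaldehyde | O=Cc1c(OCc2ccccc2)c(C(C)=O)c(OCc3ccccc3)c(C)c1OC | intermediate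
6 | 5-[[3-acetyl-2,4-bis(benzyloxy)-6-methoxy-5-methylphenyl]methylidene]-2,2-dimethyl-1,3-dioxane-4,6-dione | CC1(C)OC(=O)C(=Cc2c(OCc3ccccc3)c(C(C)=O)c(OCc4ccccc4)c(C)c2OC)C(=O)O1 | intermediate
7 | 5-[[3-acetyl-2,4-bis(benzyloxy)-6-methoxy-5-methylphenyl]methyl]-2,2-dimethyl-1,3-dioxane-4,6-dione | CC1(C)OC(=O)C(Cc2c(OCc3ccccc3)c(C(C)=O)c(OCc4ccccc4)c(C)c2OC)C(=O)O1 | intermediate
8 | 2-[[3-acetyl-2,4-bis(benzyloxy)-6-methoxy-5-methylphenyl]methyl]propanedioic acid | OC(=O)C(Cc1c(OCc2ccccc2)c(C(C)=O)c(OCc3ccccc3)c(C)c1OC)C(=O)O | intermediate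
9 | 3-[3-acetyl-2,4-bis(benzyloxy)-6-methoxy-5-methylphenyl]propanoic acid | OC(=O)CCc1c(OCc2ccccc2)c(C(C)=O)c(OCc3ccccc3)c(C)c1OC | intermediate
10 | ethoxyacetylene (ethoxyethyne) | CCOC#C | starting material
11 | 3-[3-acetyl-2,4-bis(benzyloxy)-6-methoxy-5-methylphenyl]propanoyl chloride | ClC(=O)CCc1c(OCc2ccccc2)c(C(C)=O)c(OCc3ccccc3)c(C)c1OC | intermediate
12 | 3-[3-acetyl-2,4-bis(benzyloxy)-6-methoxy-5-methylphenyl]prop-1-en-1-one | O=C=CCc1c(OCc2ccccc2)c(C(C)=O)c(OCc3ccccc3)c(C)c1OC | intermediate
13 | 4-[[3-acetyl-2,4-bis(benzyloxy)-6-methoxy-5-methylphenyl]methyl]-3-ethoxycyclobut-2-en-1-one (racemic) | O=C1C=C(OCC)C1Cc2c(OCc3ccccc3)c(C(C)=O)c(OCc4ccccc4)c(C)c2OC | intermediate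
14 | ethyl but-3-enoate | C=CCC(=O)OCC | starting material
15 | lithium 1,1-dibromopenta-1,4-dien-2-olate | [Li+].[O-]C(CC=C)=C(Br)Br | intermediate
16 | lithium pent-4-en-1-yn-1-olate | [Li+].[O-]C#CCC=C | intermediate
17 | triisopropyl(pent-4-en-1-yn-1-yloxy)silane | C=CCC#CO[Si](C(C)C)(C(C)C)C(C)C | intermediate
18 | (3Z)-5-[3-acetyl-2,4-bis(benzyloxy)-6-methoxy-5-methylphenyl]-3-ethoxypenta-1,3-dien-1-one | O=C=C/C(OCC)=C/Cc1c(OCc2ccccc2)c(C(C)=O)c(OCc3ccccc3)c(C)c1OC | intermediate
19 | 4-[(1Z)-3-[3-acetyl-2,4-bis(benzyloxy)-6-methoxy-5-methylphenyl]-1-ethoxyprop-1-enyl]-2-(prop-2-enyl)-3-(triisopropylsilyloxy)cyclobut-2-en-1-one (racemic) | O=C1C(CC=C)=C(O[Si](C(C)C)(C(C)C)C(C)C)C1/C(OCC)=C/Cc2c(OCc3ccccc3)c(C(C)=O)c(OCc4ccccc4)c(C)c2OC | intermediate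
20 | (3E,5Z)-7-[3-acetyl-2,4-bis(benzyloxy)-6-methoxy-5-methylphenyl]-5-ethoxy-2-(prop-2-enyl)-3-(triisopropylsilyloxy)hepta-1,3,5-trien-1-one | O=C=C(CC=C)/C(O[Si](C(C)C)(C(C)C)C(C)C)=C\C(OCC)=C\Cc1c(OCc2ccccc2)c(C(C)=O)c(OCc3ccccc3)c(C)c1OC | intermediate
21 | 6-[[3-acetyl-2,4-bis(benzyloxy)-6-methoxy-5-methylphenyl]methyl]-5-ethoxy-2-(prop-2-enyl)-3-(triisopropylsilyloxy)cyclohexa-2,4-dien-1-one (racemic) | O=C1C(CC=C)=C(O[Si](C(C)C)(C(C)C)C(C)C)C=C(OCC)C1Cc2c(OCc3ccccc3)c(C(C)=O)c(OCc4ccccc4)c(C)c2OC | intermediate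
22 | 1-[2,6-bis(benzyloxy)-3-[[2-ethoxy-6-hydroxy-5-(prop-2-enyl)-4-(triisopropylsilyloxy)phenyl]methyl]-4-methoxy-5-methylphenyl]ethanone | CCOc1cc(O[Si](C(C)C)(C(C)C)C(C)C)c(CC=C)c(O)c1Cc2c(OCc3ccccc3)c(C(C)=O)c(OCc4ccccc4)c(C)c2OC | intermediate
23 | butanoyl chloride | CCCC(=O)Cl | starting material
24 | 1-[3-[[3-acetyl-2,4-bis(benzyloxy)-6-methoxy-5-methylphenyl]methyl]-2-ethoxy-4-hydroxy-5-(prop-2-enyl)-6-(triisopropylsilyloxy)phenyl]butan-1-one | CCCC(=O)c1c(OCC)c(Cc2c(OCc3ccccc3)c(C(C)=O)c(OCc4ccccc4)c(C)c2OC)c(O)c(CC=C)c1O[Si](C(C)C)(C(C)C)C(C)C | intermediate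
25 | 1-[3-[(3-acetyl-2,4-dihydroxy-6-methoxy-5-methylphenyl)methyl]-2,4-dihydroxy-5-(prop-2-enyl)-6-(triisopropylsilyloxy)phenyl]butan-1-one | CCCC(=O)c1c(O)c(Cc2c(O)c(C(C)=O)c(O)c(C)c2OC)c(O)c(CC=C)c1O[Si](C(C)C)(C(C)C)C(C)C | intermediate
26 | 1-[3-[(3-acetyl-2,4-dihydroxy-6-methoxy-5-methylphenyl)methyl]-2,4-dihydroxy-5-(3-methylbut-2-enyl)-6-(triisopropylsilyloxy)phenyl]butan-1-one | CCCC(=O)c1c(O)c(Cc2c(O)c(C(C)=O)c(O)c(C)c2OC)c(O)c(CC=C(C)C)c1O[Si](C(C)C)(C(C)C)C(C)C | intermediate
27 | 1-[3-[(3-acetyl-2,4-dihydroxy-6-methoxy-5-methylphenyl)methyl]-2,4,6-trihydroxy-5-(3-methylbut-2-enyl)phenyl]butan-1-one | CCCC(=O)c1c(O)c(CC=C(C)C)c(O)c(Cc2c(O)c(C(C)=O)c(O)c(C)c2OC)c1O | target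

**Step count**

Total step count: 12. Longest linear sequence: 11 steps (steps 1–6 and 8–12); step 7 is a one-step side branch.

**Steps most likely to fail**

Step 8. The vinylogous ester 13 may open too slowly at temperatures that the siloxyalkyne survives, or the ethoxyvinylketene may dimerise or acylate the product phenol faster than it adds the alkyne. The fallback gives up building ring A and closes the methylene bridge last; it sets out from 3 and 23 and returns at target 27. Butanoyl chloride 23 would acylate phloroglucinol (AlCl3, PhNO2) to 1-(2,4,6-trihydroxyphenyl)butan-1-one F1. Prenyl bromide and aqueous KOH would C-alkylate F1 to 1-[2,4,6-trihydroxy-3-(3-methylbut-2-enyl)phenyl]butan-1-one F2. Ketone 3 would be aminomethylated at its free ring carbon with Eschenmoser's salt to 1-[3-[(dimethylamino)methyl]-2,6-dihydroxy-4-methoxy-5-methylphenyl]ethanone F3. Heating F3 with F2 in dioxane should expel dimethylamine, and the ortho-quinone methide of ring B would be captured by the one free ring carbon of F2 to give 27.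

Step 9. Acylation at the crowded carbon between the silyloxy and ethoxy groups may be slow, so that O-acylation of the free phenol, loss of the silyl group or attack on the benzyl ethers takes over. The fallback brings the carbon in as a much smaller electrophile and adjusts afterwards; it sets out from 22 and returns at 24. Rieche formylation of 22 (Cl2CHOMe, SnCl4, CH2Cl2, −78 °C) would give 3-[[3-acetyl-2,4-bis(benzyloxy)-6-methoxy-5-methylphenyl]methyl]-2-ethoxy-4-hydroxy-5-(prop-2-enyl)-6-(triisopropylsilyloxy)benzaldehyde F4. Addition of n-PrMgBr (THF, −78 °C) to the aldehyde would give 1-[3-[[3-acetyl-2,4-bis(benzyloxy)-6-methoxy-5-methylphenyl]methyl]-2-ethoxy-4-hydroxy-5-(prop-2-enyl)-6-(triisopropylsilyloxy)phenyl]butan-1-ol F5; the doubly ortho-substituted acetyl group of ring B should at most be enolised. MnO2 (CH2Cl2) would then oxidise the para-hydroxybenzylic alcohol to ketone 24.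

Step 10. The chelation-assisted loss of the ethyl group may need temperatures at which the crowded methoxy group of ring B is also attacked, or the silyl ether may be lost first so that boron ties the carbonyl to the wrong side and the ethyl ether stays. The fallback separates the two cleavages and confines the second to an ortho-carbonyl chelate; it sets out from 24 and returns at 25. BCl3 and C6HMe5 held at −78 °C would remove only the benzyl groups to give 1-[3-[(3-acetyl-2,4-dihydroxy-6-methoxy-5-methylphenyl)methyl]-2-ethoxy-4-hydroxy-5-(prop-2-enyl)-6-(triisopropylsilyloxy)phenyl]butan-1-one F6. MgI2 etherate (toluene, 80 °C) cleaves only ethers held in a magnesium chelate with an ortho carbonyl; in F6 that is the ethoxy group next to butyryl alone, which should give 25.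

**Further compounds**

F1 | step 8 | 1-(2,4,6-trihydroxyphenyl)butan-1-one | CCCC(=O)c1c(O)cc(O)cc1O
F2 | step 8 | 1-[2,4,6-trihydroxy-3-(3-methylbut-2-enyl)phenyl]butan-1-one | CCCC(=O)c1c(O)c(CC=C(C)C)c(O)cc1O
F3 | step 8 | 1-[3-[(dimethylamino)methyl]-2,6-dihydroxy-4-methoxy-5-methylphenyl]ethanone | CC(=O)c1c(O)c(CN(C)C)c(OC)c(C)c1O
F4 | step 9 | 3-[[3-acetyl-2,4-bis(benzyloxy)-6-methoxy-5-methylphenyl]methyl]-2-ethoxy-4-hydroxy-5-(prop-2-enyl)-6-(triisopropylsilyloxy)benzaldehyde | O=Cc1c(OCC)c(Cc2c(OCc3ccccc3)c(C(C)=O)c(OCc4ccccc4)c(C)c2OC)c(O)c(CC=C)c1O[Si](C(C)C)(C(C)C)C(C)C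
F5 | step 9 | 1-[3-[[3-acetyl-2,4-bis(benzyloxy)-6-methoxy-5-methylphenyl]methyl]-2-ethoxy-4-hydroxy-5-(prop-2-enyl)-6-(triisopropylsilyloxy)phenyl]butan-1-ol (racemic) | CCCC(O)c1c(OCC)c(Cc2c(OCc3ccccc3)c(C(C)=O)c(OCc4ccccc4)c(C)c2OC)c(O)c(CC=C)c1O[Si](C(C)C)(C(C)C)C(C)C
F6 | step 10 | 1-[3-[(3-acetyl-2,4-dihydroxy-6-methoxy-5-methylphenyl)methyl]-2-ethoxy-4-hydroxy-5-(prop-2-enyl)-6-(triisopropylsilyloxy)phenyl]butan-1-one | CCCC(=O)c1c(OCC)c(Cc2c(O)c(C(C)=O)c(O)c(C)c2OC)c(O)c(CC=C)c1O[Si](C(C)C)(C(C)C)C(C)C
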